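## Retrosynthetic overview

1. Last bond C5'–C6': copper-mediated Stille-type union of a dienylstannane epoxyquinol acetate with (2Z,6E)-7-iodo-2,6-dimethylhepta-2,6-dien-1-ol, with no protecting groups.
2. CH2OAc: formaldehyde Morita–Baylis–Hillman (MBH) reaction on the unveiled enone, then primary-selective acetylation; the stannane comes from hydrostannylation of a terminal enyne.
3. C4–OH and the oxirane (C5, C6) are relayed from the C1' carbinol by alkoxide-directed epoxidation and hydroxyl-directed reduction of a quinone-monoketal carbinol.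
4. C5–C1' bond and the first stereocentre (C1'): catalytic asymmetric MBH reaction of achiral 4,4-dimethoxycyclohexa-2,5-dienone with (E)-3-methylpent-2-en-4-ynal.
5. Rings: the carbocycle is bought as the quinone monoketal and the oxirane is the only ring formed (step 6). The iododienol comes from propargyl alcohol by carbomagnesiation, Negishi coupling and carboalumination.

Assumption: the target is read from the SMILES as ring (4S,5R,6R), side chain 1'S,2'E,4'E,6'E,10'Z (ring C1 = C=O, C2 = C–CH2OAc, C4 = CHOH, C5/C6 = oxirane); the antipode of the bis-thiourea in step 5 that gives the (S)-carbinol is fixed by a first run.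

## Route

Step 1
Reactants: 1 prop-2-yn-1-ol
Product: 3 (Z)-3-iodo-2-methylprop-2-en-1-ol, via vinylmagnesium alkoxide 2 (not isolated)
Conditions: MeMgBr (2.5 equiv), CuI (10 mol%), THF, −10 °C → rt; then I2, −40 → 0 °C
Reagents that add atoms: methylmagnesium bromide C[Mg]Br; iodine II
Why: Cu-catalysed anti-carbomagnesiation of the propargylic alkoxide puts Me on C2 and Mg on C3 cis to CH2O (chelate), and iodinolysis with retention gives only the (Z)-iodide.

Step 2
Reactants: 4 (4-bromobut-1-yn-1-yl)trimethylsilane; 3 (Z)-3-iodo-2-methylprop-2-en-1-ol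
Product: 7 (Z)-2-methylhept-2-en-6-yn-1-ol, via butynylzinc bromide 5 (not isolated), via silylated enynol 6 (not isolated)
Conditions: 4, Zn dust, LiCl, THF, 50 °C; then 3 (0.5 equiv, slow addition), Pd(OAc)2 (2 mol%), SPhos (4 mol%), rt; then K2CO3, MeOH, rt
Reagents that add atoms: none
Why: zinc insertion and Negishi sp3–sp2 coupling proceed with retention of the Z-alkene (excess zinc reagent covers the free OH), and carbonate methanolysis of the C–Si bond unmasks the alkyne in the same flask.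

Step 3
Reactants: 7 (Z)-2-methylhept-2-en-6-yn-1-ol
Product: 9 (2Z,6E)-7-iodo-2,6-dimethylhepta-2,6-dien-1-ol, via alkenylalane 8 (not isolated)
Conditions: AlMe3 (3 equiv), Cp2ZrCl2 (25 mol%), CH2Cl2, 0 °C → rt; then I2, THF, −30 °C
Reagents that add atoms: trimethylaluminium C[Al](C)C; iodine II
Why: Negishi Zr-catalysed syn-carboalumination (Me to the internal carbon, Al to the terminus) and iodinolysis with retention give the (E)-trisubstituted vinyl iodide; the OH travels as its aluminium alkoxide.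

Step 4
Reactants: 10 (E)-3-methylpent-2-en-4-yn-1-ol
Product: 11 (E)-3-methylpent-2-en-4-ynal
Conditions: MnO2 (15 equiv), CH2Cl2, rt; used as a solution
Reagents that add atoms: none
Why: MnO2 allylic oxidation stops at the aldehyde and does not isomerise the E-alkene.

Step 5
Reactants: 12 4,4-dimethoxycyclohexa-2,5-dien-1-one; 11 (E)-3-methylpent-2-en-4-ynal
Product: 13 2-[(1S,2E)-1-hydroxy-3-methylpent-2-en-4-yn-1-yl]-4,4-dimethoxycyclohexa-2,5-dien-1-one
Conditions: 12 (2 equiv), DMAP (30 mol%), 1,1'-(trans-cyclohexane-1,2-diyl)bis{3-[3,5-bis(trifluoromethyl)phenyl]thiourea} (single enantiomer, 20 mol%), toluene, −10 °C, 72 h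
Reagents that add atoms: none
Why: Proposed new method: a catalytic asymmetric Morita–Baylis–Hillman reaction with a p-quinone monoketal as the activated alkene – DMAP adds reversibly to C3 of 12 (the same β-onium dienolate passed through in the known pyridine/I2 α-iodination of this ketal), the C2-symmetric bis-thiourea holds the dienolate oxygen with one thiourea and the aldehyde oxygen of 11 with the other so that one aldehyde face is offered in the C–C bond-forming aldol step (this sets C1' as S), and β-elimination of DMAP returns the dienone; 11 cannot enolise and its β-carbon is fully substituted, so it reacts only 1,2, and an amine rather than a phosphine is used because a β-phosphonium adduct could lose methanol and aromatise; the closest known reaction is the thiourea/amine co-catalysed asymmetric MBH reaction of cyclohex-2-enone with aldehydes.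

Step 6
Reactants: 13 2-[(1S,2E)-1-hydroxy-3-methylpent-2-en-4-yn-1-yl]-4,4-dimethoxycyclohexa-2,5-dien-1-one
Product: 14 (1S,6R)-1-[(1S,2E)-1-hydroxy-3-methylpent-2-en-4-yn-1-yl]-5,5-dimethoxy-7-oxabicyclo[4.1.0]hept-3-en-2-one
Conditions: Ph3COOH (1.5 equiv), NaHMDS (2.2 equiv), toluene, −50 → −30 °C; AcOH quench
Reagents that add atoms: trityl hydroperoxide OOC(c1ccccc1)(c1ccccc1)c1ccccc1
Why: hydroxyl-directed nucleophilic (Weitz–Scheffer) epoxidation – in toluene the sodium alkoxide of C1' carries the peroxide to the β-carbon of its own enone (the unsubstituted enone on the far side is not reached), on the face that leaves C1'–H rather than the enynyl group next to the C4 carbonyl (minimised A(1,2) strain), which gives the (1S,6R)-oxirane.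

Step 7
Reactants: 14 (1S,6R)-1-[(1S,2E)-1-hydroxy-3-methylpent-2-en-4-yn-1-yl]-5,5-dimethoxy-7-oxabicyclo[4.1.0]hept-3-en-2-one
Product: 15 (1S,2S,6R)-1-[(1S,2E)-1-hydroxy-3-methylpent-2-en-4-yn-1-yl]-5,5-dimethoxy-7-oxabicyclo[4.1.0]hept-3-en-2-ol
Conditions: Me4NBH(OAc)3 (4 equiv), MeCN/AcOH 1:1, −30 °C
Reagents that add atoms: none
Why: Evans–Saksena hydroxyl-directed reduction – the C1'-O-bound acetoxyborohydride delivers hydride through a chair with the enynyl group equatorial, i.e. to the carbonyl face syn to the oxirane oxygen, giving the 1,3-anti diol with C4–OH trans to the epoxide (an undirected hydride would attack anti to the epoxide C–O bond and give the epimer).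

Step 8
Reactants: 15 (1S,2S,6R)-1-[(1S,2E)-1-hydroxy-3-methylpent-2-en-4-yn-1-yl]-5,5-dimethoxy-7-oxabicyclo[4.1.0]hept-3-en-2-ol
Product: 16 (1R,5S,6S)-5-hydroxy-6-[(1S,2E)-1-hydroxy-3-methylpent-2-en-4-yn-1-yl]-7-oxabicyclo[4.1.0]hept-3-en-2-one
Conditions: Montmorillonite K10, wet CH2Cl2, rt
Reagents that add atoms: water O
Why: mild acid-catalysed hydrolysis of the allylic dimethyl ketal unveils the enone without touching a stereocentre.

Step 9
Reactants: 16 (1R,5S,6S)-5-hydroxy-6-[(1S,2E)-1-hydroxy-3-methylpent-2-en-4-yn-1-yl]-7-oxabicyclo[4.1.0]hept-3-en-2-one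
Product: 17 (1R,5S,6S)-5-hydroxy-6-[(1S,2E,4E)-1-hydroxy-3-methyl-5-(tributylstannyl)penta-2,4-dien-1-yl]-7-oxabicyclo[4.1.0]hept-3-en-2-one
Conditions: Bu3SnH (1.2 equiv, slow addition), PdCl2(PPh3)2 (3 mol%), THF, 0 °C
Reagents that add atoms: tributyltin hydride CCCC[SnH](CCCC)CCCC
Why: Pd-catalysed syn-hydrostannylation of the terminal enyne puts tin on the terminal carbon and gives the (E)-dienylstannane; it is run before any allylic acetate is present and is much faster than enone reduction.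

Step 10
Reactants: 17 (1R,5S,6S)-5-hydroxy-6-[(1S,2E,4E)-1-hydroxy-3-methyl-5-(tributylstannyl)penta-2,4-dien-1-yl]-7-oxabicyclo[4.1.0]hept-3-en-2-one
Product: 18 (1R,5S,6R)-5-hydroxy-3-(hydroxymethyl)-6-[(1S,2E,4E)-1-hydroxy-3-methyl-5-(tributylstannyl)penta-2,4-dien-1-yl]-7-oxabicyclo[4.1.0]hept-3-en-2-one
Conditions: 37% aq. HCHO (5 equiv), DMAP (30 mol%), THF/H2O, rt
Reagents that add atoms: formaldehyde C=O
Why: Morita–Baylis–Hillman hydroxymethylation of the only enone (DMAP adds at C3, aldol with formaldehyde at C2, elimination); the base is too weak for Payne rearrangement and the vinylstannane is inert.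

Step 11
Reactants: 18 (1R,5S,6R)-5-hydroxy-3-(hydroxymethyl)-6-[(1S,2E,4E)-1-hydroxy-3-methyl-5-(tributylstannyl)penta-2,4-dien-1-yl]-7-oxabicyclo[4.1.0]hept-3-en-2-one
Product: 19 [(1R,5S,6R)-5-hydroxy-6-[(1S,2E,4E)-1-hydroxy-3-methyl-5-(tributylstannyl)penta-2,4-dien-1-yl]-2-oxo-7-oxabicyclo[4.1.0]hept-3-en-3-yl]methyl acetate
Conditions: AcCl (1.1 equiv), 2,4,6-collidine, CH2Cl2, −78 °C
Reagents that add atoms: acetyl chloride CC(=O)Cl
Why: kinetically controlled acylation takes the primary allylic OH; both secondary OH groups sit next to the quaternary oxirane carbon and stay free.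

Step 12
Reactants: 19 [(1R,5S,6R)-5-hydroxy-6-[(1S,2E,4E)-1-hydroxy-3-methyl-5-(tributylstannyl)penta-2,4-dien-1-yl]-2-oxo-7-oxabicyclo[4.1.0]hept-3-en-3-yl]methyl acetate; 9 (2Z,6E)-7-iodo-2,6-dimethylhepta-2,6-dien-1-ol
Product: 20 [(1R,5S,6R)-5-hydroxy-6-[(1S,2E,4E,6E,10Z)-1,12-dihydroxy-3,7,11-trimethyldodeca-2,4,6,10-tetraen-1-yl]-2-oxo-7-oxabicyclo[4.1.0]hept-3-en-3-yl]methyl acetate
Conditions: CuTC (1.5 equiv), NMP, 0 °C → rt, dark
Reagents that add atoms: none
Why: copper(I) thiophene-2-carboxylate-mediated Stille-type coupling (Sn→Cu transmetalation, then coupling with the vinyl iodide) keeps both alkene geometries, needs no palladium (the allylic acetate is not ionised) and tolerates the free hydroxyls.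

## Compound list

1 | prop-2-yn-1-ol | C#CCO | starting material
2 | bromomagnesium (Z)-3-(bromomagnesio)-2-methylprop-2-en-1-olate | Br[Mg]/C=C(/C)CO[Mg]Br | intermediate
3 | (Z)-3-iodo-2-methylprop-2-en-1-ol | I/C=C(/C)CO | intermediate
4 | (4-bromobut-1-yn-1-yl)trimethylsilane | C[Si](C)(C)C#CCCBr | starting material
5 | [4-(trimethylsilyl)but-3-yn-1-yl]zinc bromide | C[Si](C)(C)C#CCC[Zn]Br | intermediate
6 | (Z)-2-methyl-7-(trimethylsilyl)hept-2-en-6-yn-1-ol | C[Si](C)(C)C#CCC/C=C(/C)CO | intermediate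
7 | (Z)-2-methylhept-2-en-6-yn-1-ol | C#CCC/C=C(/C)CO | intermediate
8 | dimethylaluminium (2Z,6E)-7-(dimethylalumanyl)-2,6-dimethylhepta-2,6-dien-1-olate | C[Al](C)/C=C(\C)CC/C=C(/C)CO[Al](C)C | intermediate
9 | (2Z,6E)-7-iodo-2,6-dimethylhepta-2,6-dien-1-ol | I/C=C(\C)CC/C=C(/C)CO | intermediate
10 | (E)-3-methylpent-2-en-4-yn-1-ol | C#C/C(C)=C/CO | starting material
11 | (E)-3-methylpent-2-en-4-ynal | C#C/C(C)=C/C=O | intermediate
12 | 4,4-dimethoxycyclohexa-2,5-dien-1-one | COC1(OC)C=CC(=O)C=C1 | starting material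
13 | 2-[(1S,2E)-1-hydroxy-3-methylpent-2-en-4-yn-1-yl]-4,4-dimethoxycyclohexa-2,5-dien-1-one | O=C1C=CC(OC)(OC)C=C1[C@@H](O)/C=C(C)/C#C | intermediate
14 | (1S,6R)-1-[(1S,2E)-1-hydroxy-3-methylpent-2-en-4-yn-1-yl]-5,5-dimethoxy-7-oxabicyclo[4.1.0]hept-3-en-2-one | C1=CC(=O)[C@@]2([C@@H](O)/C=C(C)/C#C)O[C@H]2C1(OC)OC | intermediate
15 | (1S,2S,6R)-1-[(1S,2E)-1-hydroxy-3-methylpent-2-en-4-yn-1-yl]-5,5-dimethoxy-7-oxabicyclo[4.1.0]hept-3-en-2-ol | C1=C[C@H](O)[C@@]2([C@@H](O)/C=C(C)/C#C)O[C@H]2C1(OC)OC | intermediate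
16 | (1R,5S,6S)-5-hydroxy-6-[(1S,2E)-1-hydroxy-3-methylpent-2-en-4-yn-1-yl]-7-oxabicyclo[4.1.0]hept-3-en-2-one | C1=C[C@H](O)[C@@]2([C@@H](O)/C=C(C)/C#C)O[C@H]2C1=O | intermediate
17 | (1R,5S,6S)-5-hydroxy-6-[(1S,2E,4E)-1-hydroxy-3-methyl-5-(tributylstannyl)penta-2,4-dien-1-yl]-7-oxabicyclo[4.1.0]hept-3-en-2-one | C1=C[C@H](O)[C@@]2([C@@H](O)/C=C(C)/C=C/[Sn](CCCC)(CCCC)CCCC)O[C@H]2C1=O | intermediate
18 | (1R,5S,6R)-5-hydroxy-3-(hydroxymethyl)-6-[(1S,2E,4E)-1-hydroxy-3-methyl-5-(tributylstannyl)penta-2,4-dien-1-yl]-7-oxabicyclo[4.1.0]hept-3-en-2-one | OCC1=C[C@H](O)[C@@]2([C@@H](O)/C=C(C)/C=C/[Sn](CCCC)(CCCC)CCCC)O[C@H]2C1=O | intermediate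
19 | [(1R,5S,6R)-5-hydroxy-6-[(1S,2E,4E)-1-hydroxy-3-methyl-5-(tributylstannyl)penta-2,4-dien-1-yl]-2-oxo-7-oxabicyclo[4.1.0]hept-3-en-3-yl]methyl acetate | CC(=O)OCC1=C[C@H](O)[C@@]2([C@@H](O)/C=C(C)/C=C/[Sn](CCCC)(CCCC)CCCC)O[C@H]2C1=O | intermediate
20 | [(1R,5S,6R)-5-hydroxy-6-[(1S,2E,4E,6E,10Z)-1,12-dihydroxy-3,7,11-trimethyldodeca-2,4,6,10-tetraen-1-yl]-2-oxo-7-oxabicyclo[4.1.0]hept-3-en-3-yl]methyl acetate | CC(=O)OCC1=C[C@H](O)[C@@]2([C@@H](O)/C=C(C)/C=C/C=C(\C)CC/C=C(/C)CO)O[C@H]2C1=O | target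

## Step count and risks

Total steps: 12. Longest linear sequence: 9 (steps 4–12, from 10 to 20); the iodide arm is 3 steps (1–3) and joins in step 12.

The three steps most likely to fail:

Step 5 (the proposed asymmetric MBH reaction): the β-carbon of 12 is neopentyl-like and 11 is a conjugated aldehyde, so turnover or ee may be low. The fallback uses known chemistry only, sets out from 12 and 11 and comes back at 13. α-Iodination of 12 (I2, pyridine, CH2Cl2) gives 2-iodo-4,4-dimethoxycyclohexa-2,5-dien-1-one F1. Nozaki–Hiyama–Kishi coupling of F1 with 11 (CrCl2, cat. NiCl2, DMF) gives racemic 2-[(2E)-1-hydroxy-3-methylpent-2-en-4-yn-1-yl]-4,4-dimethoxycyclohexa-2,5-dien-1-one F2. Acylative kinetic resolution of F2 with a chiral isothiourea (HyperBTM 2 mol%, isobutyric anhydride 0.55 equiv, i-Pr2NEt, CHCl3, 0 °C) converts the (R)-alcohol into (1R,2E)-1-(3,3-dimethoxy-6-oxocyclohexa-1,4-dien-1-yl)-3-methylpent-2-en-4-yn-1-yl 2-methylpropanoate F3 and leaves the (S)-alcohol 13, so the first stereocentre is still fixed by a metal-free catalyst.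

Step 6 (directed epoxidation): the unsubstituted enone could compete, or a chelated conformer could deliver oxygen to the wrong face. The fallback sets out from 13 and comes back at 14 in one operation, replacing substrate-directed nucleophilic delivery by reagent-controlled electrophilic oxygen transfer. Titanium–tartrate epoxidation (Ti(OiPr)4, L-(+)-diisopropyl tartrate, TBHP, 4 Å sieves, CH2Cl2, −20 °C) can only reach the alkene that carries the carbinol, and the tartrate (the matched antipode for the (S)-carbinol by the usual mnemonic) fixes the face. It makes no new compound (F0).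

Step 10 (late hydroxymethylation on a stannane-bearing epoxy enone): conversion may be slow or the γ-hydroxy epoxy enone may degrade. The fallback sets out from 16 and comes back at 18, swapping the order of stannylation and C1 introduction. α-Iodination of 16 (I2, pyridine, CH2Cl2) gives (1R,5S,6R)-5-hydroxy-6-[(1S,2E)-1-hydroxy-3-methylpent-2-en-4-yn-1-yl]-3-iodo-7-oxabicyclo[4.1.0]hept-3-en-2-one F4. Stille coupling of F4 with (tributylstannyl)methanol (Pd2(dba)3, AsPh3, NMP, 40 °C) gives (1R,5S,6R)-5-hydroxy-3-(hydroxymethyl)-6-[(1S,2E)-1-hydroxy-3-methylpent-2-en-4-yn-1-yl]-7-oxabicyclo[4.1.0]hept-3-en-2-one F5. Hydrostannylation of F5 under the step 9 conditions gives 18.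

## Further compounds

F1 | step 5 | 2-iodo-4,4-dimethoxycyclohexa-2,5-dien-1-one | COC1(OC)C=CC(=O)C(I)=C1
F2 | step 5 | racemic 2-[(2E)-1-hydroxy-3-methylpent-2-en-4-yn-1-yl]-4,4-dimethoxycyclohexa-2,5-dien-1-one | O=C1C=CC(OC)(OC)C=C1C(O)/C=C(C)/C#C
F3 | step 5 | (1R,2E)-1-(3,3-dimethoxy-6-oxocyclohexa-1,4-dien-1-yl)-3-methylpent-2-en-4-yn-1-yl 2-methylpropanoate | O=C1C=CC(OC)(OC)C=C1[C@H](OC(=O)C(C)C)/C=C(C)/C#C
F0 | step 6 | none | none
F4 | step 10 | (1R,5S,6R)-5-hydroxy-6-[(1S,2E)-1-hydroxy-3-methylpent-2-en-4-yn-1-yl]-3-iodo-7-oxabicyclo[4.1.0]hept-3-en-2-one | IC1=C[C@H](O)[C@@]2([C@@H](O)/C=C(C)/C#C)O[C@H]2C1=O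
F5 | step 10 | (1R,5S,6R)-5-hydroxy-3-(hydroxymethyl)-6-[(1S,2E)-1-hydroxy-3-methylpent-2-en-4-yn-1-yl]-7-oxabicyclo[4.1.0]hept-3-en-2-one | OCC1=C[C@H](O)[C@@]2([C@@H](O)/C=C(C)/C#C)O[C@H]2C1=O
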